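The target is read as a labd-7-ene whose ring B hides a cyclohexene retron: the six carbons C5–C10 are the sum of a C5=C6–C7=C8 diene and a C9=C10 dienophile, already linked through C1–C4 of ring A. An amine-catalysed intramolecular Diels–Alder reaction of an achiral open-chain trienal therefore forms C5–C10 and C8–C9, closes rings A and B together and sets C5, C8, C9 and C10 in one operation. The precursor is a (2E,8E,10E)-3,7,7-trimethyldodeca-2,8,10-trienal carrying C17 as a silyloxymethyl group on the diene terminus. The C12–C15 arm with C13 comes from the chiral pool by Wittig coupling at C11.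

Key step: step 8

Remarks
- Numbering: labdane numbering is used for all bicyclic compounds (ring A = C1–C5 and C10; ring B = C5–C10; chain C11–C15 on C9; C16 on C13; C17 on C8; C18 and C19 on C4; C20 on C10); β is the face of C20. The target is (5S,9R,10S,13S).
- Assumption: isobutyronitrile, 5-iodopent-1-yne, triethyl 4-phosphonocrotonate and (2R)-4-methoxy-2-methyl-4-oxobutanoic acid (the half-ester of (R)-methylsuccinic acid with the free acid on the branched carbon) are bought; the half-ester is used because the future C12 and C15 are then already differentiated.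
- Design: C17 is carried as a tert-butyldiphenylsilyl ether, which tolerates Me3Al and the aqueous acid salt of the key step. The E enal is built by stereospecific carbometalation, so no E/Z separation is needed.

Step 1
Reactants: 1 isobutyronitrile; 2 5-iodopent-1-yne
Product: 4 2,2-dimethylhept-6-ynenitrile, via lithiated nitrile 3 (not isolated)
Conditions: LiN(i-Pr)2 (1.3 equiv), 1 (1.3 equiv), THF, −78 °C; then 2, −78 °C → rt
Reagents that add atoms: none
Why: Alkylation of a metallated nitrile: the compact, strongly nucleophilic anion 3 should displace the primary iodide by SN2 faster than it removes the acetylenic proton, building the quaternary carbon that becomes C4.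

Step 2
Reactants: 4 2,2-dimethylhept-6-ynenitrile
Product: 6 2,2-dimethylhept-6-ynal, via N-aluminoimine 5 (not isolated)
Conditions: i-Bu2AlH (1.2 equiv), CH2Cl2, −78 → 0 °C; then 1 M aq. HCl, 0 °C
Reagents that add atoms: water, O
Why: Partial reduction of a nitrile with i-Bu2AlH stops at the N-aluminoimine, which is hydrolysed to the aldehyde on acidic work-up, so over-reduction is excluded and the alkyne is untouched at low temperature.

Step 3
Reactants: 6 2,2-dimethylhept-6-ynal; 7 triethyl 4-phosphonocrotonate
Product: 9 ethyl (2E,4E)-6,6-dimethylundeca-2,4-dien-10-ynoate, via lithiated phosphonate 8 (not isolated)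
Conditions: 7 (1.3 equiv), LiN(SiMe3)2 (1.25 equiv), THF, −78 °C; then 6, −78 °C → rt
Reagents that add atoms: none
Why: Vinylogous Horner–Wadsworth–Emmons olefination: the stabilised allylic phosphonate anion adds through its α-carbon to the non-enolisable α-quaternary aldehyde, and the bulky substituent should enforce the E geometry of the new C5=C6 bond.

Step 4
Reactants: 9 ethyl (2E,4E)-6,6-dimethylundeca-2,4-dien-10-ynoate
Product: 10 (2E,4E)-6,6-dimethylundeca-2,4-dien-10-yn-1-ol
Conditions: i-Bu2AlH (2.5 equiv), CH2Cl2, −78 °C; aq. KNaC4H4O6 work-up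
Reagents that add atoms: none
Why: 1,2-Reduction of the dienoate by i-Bu2AlH gives the dienyl alcohol without touching alkene geometry or the alkyne.

Step 5
Reactants: 10 (2E,4E)-6,6-dimethylundeca-2,4-dien-10-yn-1-ol
Product: 11 tert-butyl{[(2E,4E)-6,6-dimethylundeca-2,4-dien-10-yn-1-yl]oxy}diphenylsilane
Conditions: TBDPSCl, imidazole, CH2Cl2, 0 °C → rt
Reagents that add atoms: tert-butyl(chloro)diphenylsilane, CC(C)(C)[Si](Cl)(c1ccccc1)c1ccccc1
Why: Silylation of the primary alcohol; the tert-butyldiphenylsilyl ether is chosen for its stability toward Me3Al in step 6 and toward the aqueous ammonium salt in step 8.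

Step 6
Reactants: 11 tert-butyl{[(2E,4E)-6,6-dimethylundeca-2,4-dien-10-yn-1-yl]oxy}diphenylsilane
Product: 14 (2E,8E,10E)-12-[(tert-butyldiphenylsilyl)oxy]-3,7,7-trimethyldodeca-2,8,10-trien-1-ol, via alkenylalane 12 (not isolated), via lithium alanate 13 (not isolated)
Conditions: Me3Al (2.5 equiv), Cp2ZrCl2 (0.25 equiv), CH2Cl2, 0 °C → rt; volatiles removed; hexane/THF, n-BuLi, −78 → 0 °C; (CH2O)n, rt; aq. work-up
Reagents that add atoms: trimethylaluminium, C[Al](C)C; paraformaldehyde (formaldehyde unit), C=O
Why: Zirconium-catalysed methylalumination of the terminal alkyne (Negishi carboalumination) adds CH3 and Al syn with Al at the terminus, and the alanate attacks formaldehyde with retention, so the trisubstituted C9=C10 alkene should arise as the E isomer by mechanism while the internal diene and the silyl ether stay inert.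

Step 7
Reactants: 14 (2E,8E,10E)-12-[(tert-butyldiphenylsilyl)oxy]-3,7,7-trimethyldodeca-2,8,10-trien-1-ol
Product: 15 (2E,8E,10E)-12-[(tert-butyldiphenylsilyl)oxy]-3,7,7-trimethyldodeca-2,8,10-trienal
Conditions: MnO2 (excess), CH2Cl2, rt
Reagents that add atoms: none
Why: Allylic oxidation with activated MnO2 converts the primary allylic alcohol into the enal under neutral conditions that should not isomerise the E alkene.

Step 8
Reactants: 15 (2E,8E,10E)-12-[(tert-butyldiphenylsilyl)oxy]-3,7,7-trimethyldodeca-2,8,10-trienal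
Product: 18 (1S,2S,4aS,8aS)-2-{[(tert-butyldiphenylsilyl)oxy]methyl}-5,5,8a-trimethyl-1,2,4a,5,6,7,8,8a-octahydronaphthalene-1-carbaldehyde, via substrate iminium triflate 16 (not isolated), via adduct iminium triflate 17 (not isolated)
Conditions: (2S,5S)-5-benzyl-2-tert-butyl-3-methylimidazolidin-4-one (20 mol %), CF3SO3H (20 mol %), MeCN/H2O (98:2), 5 °C → rt
Reagents that add atoms: water, O (returns the formyl oxygen on hydrolysis of 17)
Why: Proposed new method: the amine salt condenses with enal 15 to the E iminium ion 16, whose lowered LUMO lets C9=C10 add suprafacially to the s-cis C5=C6–C7=C8 diene in a concerted, asynchronous [4+2] cycloaddition (C5–C10 leading C8–C9), and hydrolysis of adduct iminium 17 frees 18 and the amine. The closest known reaction type is the imidazolidinone-salt-catalysed type 1 intramolecular Diels–Alder reaction of (2E,7E,9E)-deca-2,7,9-trienals to trans-fused octalin carbaldehydes; a β,β-disubstituted enal that forms a quaternary carbon has not been shown, although such enals are known to form reactive iminium ions with these amines. Ring B closes as the cyclohexene made from the four diene carbons plus C9 and C10, and ring A closes in the same event as the six-membered tether ring (C10, C1–C4, C5) when C5–C10 forms. C10 and C9 (C20 cis to C11) follow from the E geometry of the enal, C5 (H-5 trans to C20) from the transition state with the iminium group endo and the chair-like tether exo, C8 (C17 cis to C11) from the E,E diene under the same endo topology, and the absolute sense from the benzyl group of the (5S) amine, which covers one face of the E iminium so that the diene adds to the C10-Re/C9-Si face and makes C10 S. The step needs endo over exo selectivity, enantiofacial selectivity and retention of the E enal geometry: the terminal formyl group on an E dienophile and the four-carbon tether biased by the C4 gem-dimethyl group favour the endo, trans-fused mode, the amine supplies the facial bias, and the low temperature and the stereodefined enal from step 6 limit E/Z leakage through the dienamine.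

Step 9
Reactants: 19 (2R)-4-methoxy-2-methyl-4-oxobutanoic acid
Product: 20 methyl (3R)-4-hydroxy-3-methylbutanoate
Conditions: BH3·SMe2 (1.1 equiv), THF, −10 °C → rt; MeOH quench; used at once
Reagents that add atoms: none
Why: Chemoselective borane reduction of the carboxylic acid (through an acyloxyborane) beside the methyl ester; the stereocentre is not at a reacting carbon and is retained.

Step 10
Reactants: 20 methyl (3R)-4-hydroxy-3-methylbutanoate
Product: 21 methyl (3R)-4-iodo-3-methylbutanoate
Conditions: PPh3, I2, imidazole, CH2Cl2, 0 °C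
Reagents that add atoms: iodine, II
Why: Appel-type iodination of the primary alcohol through the alkoxyphosphonium iodide is fast at 0 °C, which should forestall lactonisation of the γ-hydroxy ester.

Step 11
Reactants: 21 methyl (3R)-4-iodo-3-methylbutanoate
Product: 22 [(2R)-4-methoxy-2-methyl-4-oxobutyl]triphenylphosphonium iodide
Conditions: PPh3 (1.5 equiv), MeCN, 80 °C
Reagents that add atoms: triphenylphosphine, c1ccc(cc1)P(c1ccccc1)c1ccccc1
Why: SN2 quaternisation of triphenylphosphine by the primary iodide gives the Wittig salt that carries C12–C16 with C13 already set.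

Step 12
Reactants: 22 [(2R)-4-methoxy-2-methyl-4-oxobutyl]triphenylphosphonium iodide; 18 (1S,2S,4aS,8aS)-2-{[(tert-butyldiphenylsilyl)oxy]methyl}-5,5,8a-trimethyl-1,2,4a,5,6,7,8,8a-octahydronaphthalene-1-carbaldehyde
Product: 24 methyl (11Z,13R)-17-[(tert-butyldiphenylsilyl)oxy]labda-6,11-dien-15-oate, via phosphorus ylide 23 (not isolated)
Conditions: 22 (1.6 equiv), NaN(SiMe3)2 (1.5 equiv), THF, −78 → 0 °C; then 18, −78 °C → rt
Reagents that add atoms: none
Why: Wittig olefination with a non-stabilised ylide forms the C11=C12 bond (Z expected, geometry irrelevant because step 15 saturates it); the salt is kept in slight excess over the base so that no free amide meets the C9–H next to the formyl group, and C13 is not acidic.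

Step 13
Reactants: 24 methyl (11Z,13R)-17-[(tert-butyldiphenylsilyl)oxy]labda-6,11-dien-15-oate
Product: 25 methyl (11Z,13R)-17-hydroxylabda-6,11-dien-15-oate
Conditions: Bu4NF, AcOH, THF, 0 °C → rt
Reagents that add atoms: none
Why: Fluoride-mediated cleavage of the silyl ether, buffered by acetic acid so that the methyl ester is spared.

Step 14
Reactants: 25 methyl (11Z,13R)-17-hydroxylabda-6,11-dien-15-oate
Product: 27 methyl (11Z,13R)-17-oxolabda-7,11-dien-15-oate, via unconjugated aldehyde 26 (not isolated)
Conditions: Dess–Martin periodinane, CH2Cl2, 0 °C → rt; aq. NaHCO3 wash; then DBU (0.2 equiv), CH2Cl2, rt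
Reagents that add atoms: none
Why: Dess–Martin oxidation gives the β,γ-unsaturated aldehyde, whose acidic C8–H is removed by DBU and whose dienolate is reprotonated at C6, which moves the alkene into conjugation as the more stable C7=C8 enal and deletes the C8 stereocentre; C9–H is not vinylogously acidic and should stay untouched.

Step 15
Reactants: 27 methyl (11Z,13R)-17-oxolabda-7,11-dien-15-oate
Product: 28 methyl (13S)-17-oxolabd-7-en-15-oate
Conditions: H2 (1 atm), RhCl(PPh3)3 (10 mol %), PhMe, rt
Reagents that add atoms: none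
Why: Homogeneous hydrogenation with RhCl(PPh3)3 should saturate the 1,2-disubstituted C11=C12 alkene and leave the trisubstituted, conjugated C7=C8 enal alone; no stereocentre is created and C13 is retained (its descriptor changes to S only through the priority rules).

Step 16
Reactants: 28 methyl (13S)-17-oxolabd-7-en-15-oate
Product: 29 (13S)-labd-7-ene-15,17-diol
Conditions: i-Bu2AlH (5 equiv), CH2Cl2, −78 → 0 °C; aq. KNaC4H4O6 work-up
Reagents that add atoms: none
Why: i-Bu2AlH reduces the enal by 1,2-addition to the allylic alcohol and the methyl ester to the primary alcohol in one operation.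

Step 17
Reactants: 29 (13S)-labd-7-ene-15,17-diol
Product: 30 (5S,9R,10S,13S)-labd-7-ene-15,17-diyl diacetate
Conditions: Ac2O, pyridine, DMAP (cat.), CH2Cl2, rt
Reagents that add atoms: acetic anhydride, CC(=O)OC(C)=O
Why: DMAP-catalysed acylation of both primary alcohols gives the diacetate.

Compound list
1 | isobutyronitrile (2-methylpropanenitrile) | CC(C)C#N | starting material
2 | 5-iodopent-1-yne | C#CCCCI | starting material
3 | lithiated isobutyronitrile (lithium 2-cyanopropan-2-ide) | [Li+].C[C-](C)C#N | intermediate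
4 | 2,2-dimethylhept-6-ynenitrile | C#CCCCC(C)(C)C#N | intermediate
5 | N-(diisobutylalumanyl)-2,2-dimethylhept-6-yn-1-imine | C#CCCCC(C)(C)C=N[Al](CC(C)C)CC(C)C | intermediate
6 | 2,2-dimethylhept-6-ynal | C#CCCCC(C)(C)C=O | intermediate
7 | triethyl 4-phosphonocrotonate, ethyl (2E)-4-(diethoxyphosphoryl)but-2-enoate | CCOC(=O)/C=C/CP(=O)(OCC)OCC | starting material
8 | lithium salt of 7 (phosphonate-stabilised allyl anion) | [Li+].CCOC(=O)/C=C/[CH-]P(=O)(OCC)OCC | intermediate
9 | ethyl (2E,4E)-6,6-dimethylundeca-2,4-dien-10-ynoate | CCOC(=O)/C=C/C=C/C(C)(C)CCCC#C | intermediate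
10 | (2E,4E)-6,6-dimethylundeca-2,4-dien-10-yn-1-ol | OC/C=C/C=C/C(C)(C)CCCC#C | intermediate
11 | tert-butyl{[(2E,4E)-6,6-dimethylundeca-2,4-dien-10-yn-1-yl]oxy}diphenylsilane | C#CCCCC(C)(C)/C=C/C=C/CO[Si](c1ccccc1)(c1ccccc1)C(C)(C)C | intermediate
12 | dimethyl[(1E,7E,9E)-11-(tert-butyldiphenylsilyloxy)-2,6,6-trimethylundeca-1,7,9-trien-1-yl]alumane | C[Al](C)/C=C(\C)CCCC(C)(C)/C=C/C=C/CO[Si](c1ccccc1)(c1ccccc1)C(C)(C)C | intermediate
13 | lithium butyl(dimethyl)[(1E,7E,9E)-11-(tert-butyldiphenylsilyloxy)-2,6,6-trimethylundeca-1,7,9-trien-1-yl]alanate | [Li+].CCCC[Al-](C)(C)/C=C(\C)CCCC(C)(C)/C=C/C=C/CO[Si](c1ccccc1)(c1ccccc1)C(C)(C)C | intermediate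
14 | (2E,8E,10E)-12-[(tert-butyldiphenylsilyl)oxy]-3,7,7-trimethyldodeca-2,8,10-trien-1-ol | OC/C=C(\C)CCCC(C)(C)/C=C/C=C/CO[Si](c1ccccc1)(c1ccccc1)C(C)(C)C | intermediate
15 | (2E,8E,10E)-12-[(tert-butyldiphenylsilyl)oxy]-3,7,7-trimethyldodeca-2,8,10-trienal (achiral key-step precursor) | O=C/C=C(\C)CCCC(C)(C)/C=C/C=C/CO[Si](c1ccccc1)(c1ccccc1)C(C)(C)C | intermediate
16 | E-iminium triflate of 15 with (2S,5S)-5-benzyl-2-tert-butyl-3-methylimidazolidin-4-one (enal chain anti to the tert-butyl-bearing ring carbon) | CN1C(=O)[C@H](Cc2ccccc2)/[N+](=C\C=C(/C)CCCC(C)(C)/C=C/C=C/CO[Si](c2ccccc2)(c2ccccc2)C(C)(C)C)[C@@H]1C(C)(C)C.[O-]S(=O)(=O)C(F)(F)F | intermediate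
17 | iminium triflate of adduct 18 with the same amine | CN1C(=O)[C@H](Cc2ccccc2)/[N+](=C\[C@H]3[C@@H](CO[Si](c2ccccc2)(c2ccccc2)C(C)(C)C)C=C[C@H]4C(C)(C)CCC[C@]34C)[C@@H]1C(C)(C)C.[O-]S(=O)(=O)C(F)(F)F | intermediate
18 | (1S,2S,4aS,8aS)-2-{[(tert-butyldiphenylsilyl)oxy]methyl}-5,5,8a-trimethyl-1,2,4a,5,6,7,8,8a-octahydronaphthalene-1-carbaldehyde; labdane numbering (5S,8S,9S,10S), C6=C7, C11 formyl β, C17 β, C20 β, H-5 α | O=C[C@H]1[C@@H](CO[Si](c2ccccc2)(c2ccccc2)C(C)(C)C)C=C[C@H]2C(C)(C)CCC[C@]12C | intermediate
19 | (2R)-4-methoxy-2-methyl-4-oxobutanoic acid | COC(=O)C[C@@H](C)C(=O)O | starting material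
20 | methyl (3R)-4-hydroxy-3-methylbutanoate | COC(=O)C[C@@H](C)CO | intermediate
21 | methyl (3R)-4-iodo-3-methylbutanoate | COC(=O)C[C@@H](C)CI | intermediate
22 | [(2R)-4-methoxy-2-methyl-4-oxobutyl]triphenylphosphonium iodide | [I-].COC(=O)C[C@@H](C)C[P+](c1ccccc1)(c1ccccc1)c1ccccc1 | intermediate
23 | methyl (3R)-3-methyl-4-(triphenyl-λ5-phosphanylidene)butanoate | COC(=O)C[C@@H](C)C=P(c1ccccc1)(c1ccccc1)c1ccccc1 | intermediate
24 | methyl (11Z,13R)-17-[(tert-butyldiphenylsilyl)oxy]labda-6,11-dien-15-oate (C17 β on C8, H-5 α, H-9 α) | COC(=O)C[C@@H](C)/C=C\[C@H]1[C@@H](CO[Si](c2ccccc2)(c2ccccc2)C(C)(C)C)C=C[C@H]2C(C)(C)CCC[C@]12C | intermediate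
25 | methyl (11Z,13R)-17-hydroxylabda-6,11-dien-15-oate | COC(=O)C[C@@H](C)/C=C\[C@H]1[C@@H](CO)C=C[C@H]2C(C)(C)CCC[C@]12C | intermediate
26 | methyl (11Z,13R)-17-oxolabda-6,11-dien-15-oate | COC(=O)C[C@@H](C)/C=C\[C@H]1[C@@H](C=O)C=C[C@H]2C(C)(C)CCC[C@]12C | intermediate
27 | methyl (11Z,13R)-17-oxolabda-7,11-dien-15-oate | COC(=O)C[C@@H](C)/C=C\[C@H]1C(C=O)=CC[C@H]2C(C)(C)CCC[C@]12C | intermediate
28 | methyl (13S)-17-oxolabd-7-en-15-oate | COC(=O)C[C@@H](C)CC[C@H]1C(C=O)=CC[C@H]2C(C)(C)CCC[C@]12C | intermediate
29 | (13S)-labd-7-ene-15,17-diol | OCC[C@@H](C)CC[C@H]1C(CO)=CC[C@H]2C(C)(C)CCC[C@]12C | intermediate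
30 | (5S,9R,10S,13S)-labd-7-ene-15,17-diyl diacetate (CNP0294037.1) | CC(=O)OCC[C@@H](C)CC[C@H]1C(COC(C)=O)=CC[C@H]2C(C)(C)CCC[C@]12C | target

Total step count: 17. Longest linear sequence: 14 steps (steps 1–8, then 12–17); the side-chain salt takes 3 steps (9–11).

Steps most likely to fail

1. Step 8 (Proposed new method). What may go wrong:
- Turnover may be slow or absent, because the first bond has to form at the fully substituted C10 of the iminium ion, next to the quaternary C4.
- The E enal geometry may leak through reversible dienamine formation, which would give the C9 epimer.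
- The endo preference may be eroded by the 1,3-diaxial C19/C20 contact that develops in the trans-fused transition state.
- Facial discrimination may be weak on a β,β-disubstituted iminium ion.

Fallback with known chemistry: setting out from 15, the cycloaddition would be run with an achiral Lewis acid (Me2AlCl, CH2Cl2, −78 → 0 °C). This is an established way of closing terminally activated deca-trienes to angularly methylated trans-octalins. It should give 18 as a racemate, that is, together with the mirror-image aldehyde F1. The mixture would be condensed with (1R,2R)-N,N'-dimethyl-1,2-diphenylethane-1,2-diamine (Et2O, 4 Å molecular sieves, rt) to give imidazolidine F2 (from 18) and imidazolidine F3 (from F1). Because the diamine is C2-symmetric, the aminal carbon is no new stereocentre and only two diastereomers arise. After chromatographic separation, F2 (configuration to be assigned by X-ray analysis or by correlation with 30) would be hydrolysed with dilute aq. HCl in Et2O at 0 °C. The route is rejoined at 18.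

2. Step 12. What may go wrong:
- The β-branched ylide may add sluggishly to the congested C11 carbonyl, which is flanked by C10 and C8.
- The basic ylide may enolise the aldehyde and epimerise C9.
- The ester-bearing ylide may condense with itself.

Fallback: setting out from 21 and 18, the coupling would be changed to a Julia–Kocienski olefination. Iodide 21 and 1-phenyl-1H-tetrazole-5-thiol (K2CO3, acetone, rt) should give sulfide F4. Oxidation with H2O2 and (NH4)6Mo7O24 (cat.) in EtOH should give sulfone F5. Metalation with KN(SiMe3)2 in DME at −60 °C in the presence of 18 should give the (11E)-alkene F6 by addition, Smiles rearrangement and loss of SO2. F6 would be taken through steps 13 and 14 unchanged, via the (11E)-alcohol F7 and the non-isolated (11E)-unconjugated aldehyde F8, to the (11E)-enal F9. Hydrogenation of F9 as in step 15 removes the geometric difference, and the route is rejoined at 28.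

3. Step 15. What may go wrong:
- Hydrogen uptake may be slow at the doubly α-branched Z alkene.
- Rhodium-hydride-mediated alkene migration toward C12=C13 would erase the C13 configuration.
- The enal may be partly reduced or decarbonylated.

Fallback: setting out from 27, the saturation would be postponed and done without a metal. Reduction with i-Bu2AlH as in step 16 should give dienediol F10, and acetylation as in step 17 should give diene diacetate F11. Diimide, generated in the flask from 2-nitrobenzenesulfonohydrazide and Et3N in CH2Cl2 at rt, transfers H2 in a concerted syn manner. It should reduce only the disubstituted C11=C12 alkene, with no alkene migration and no hydrogenolysis of the allylic acetate. This gives the target directly, and the route is rejoined at 30.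

Further compounds
F1 | step 8 | (1R,2R,4aR,8aR)-2-{[(tert-butyldiphenylsilyl)oxy]methyl}-5,5,8a-trimethyl-1,2,4a,5,6,7,8,8a-octahydronaphthalene-1-carbaldehyde (enantiomer of 18) | O=C[C@@H]1[C@H](CO[Si](c2ccccc2)(c2ccccc2)C(C)(C)C)C=C[C@@H]2C(C)(C)CCC[C@@]12C
F2 | step 8 | (4R,5R)-1,3-dimethyl-4,5-diphenylimidazolidine aminal of 18 (imidazolidine C2 bonded to C9) | CN1C([C@H]3[C@@H](CO[Si](c5ccccc5)(c6ccccc6)C(C)(C)C)C=C[C@H]4C(C)(C)CCC[C@]34C)N(C)[C@H](c7ccccc7)[C@H]1c8ccccc8
F3 | step 8 | (4R,5R)-1,3-dimethyl-4,5-diphenylimidazolidine aminal of F1 | CN1C([C@@H]3[C@H](CO[Si](c5ccccc5)(c6ccccc6)C(C)(C)C)C=C[C@@H]4C(C)(C)CCC[C@@]34C)N(C)[C@H](c7ccccc7)[C@H]1c8ccccc8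
F4 | step 12 | methyl (3R)-3-methyl-4-[(1-phenyl-1H-tetrazol-5-yl)sulfanyl]butanoate | COC(=O)C[C@@H](C)CSc1nnnn1-c1ccccc1
F5 | step 12 | methyl (3R)-3-methyl-4-[(1-phenyl-1H-tetrazol-5-yl)sulfonyl]butanoate | COC(=O)C[C@@H](C)CS(=O)(=O)c1nnnn1-c1ccccc1
F6 | step 12 | methyl (11E,13R)-17-[(tert-butyldiphenylsilyl)oxy]labda-6,11-dien-15-oate | COC(=O)C[C@@H](C)/C=C/[C@H]1[C@@H](CO[Si](c2ccccc2)(c2ccccc2)C(C)(C)C)C=C[C@H]2C(C)(C)CCC[C@]12C
F7 | step 12 | methyl (11E,13R)-17-hydroxylabda-6,11-dien-15-oate | COC(=O)C[C@@H](C)/C=C/[C@H]1[C@@H](CO)C=C[C@H]2C(C)(C)CCC[C@]12C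
F8 | step 12 | methyl (11E,13R)-17-oxolabda-6,11-dien-15-oate | COC(=O)C[C@@H](C)/C=C/[C@H]1[C@@H](C=O)C=C[C@H]2C(C)(C)CCC[C@]12C
F9 | step 12 | methyl (11E,13R)-17-oxolabda-7,11-dien-15-oate | COC(=O)C[C@@H](C)/C=C/[C@H]1C(C=O)=CC[C@H]2C(C)(C)CCC[C@]12C
F10 | step 15 | (11Z,13R)-labda-7,11-diene-15,17-diol | OCC[C@@H](C)/C=C\[C@H]1C(CO)=CC[C@H]2C(C)(C)CCC[C@]12C
F11 | step 15 | (11Z,13R)-labda-7,11-diene-15,17-diyl diacetate | CC(=O)OCC[C@@H](C)/C=C\[C@H]1C(COC(C)=O)=CC[C@H]2C(C)(C)CCC[C@]12C
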